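(The data are simulated from invented constants.)

The birch run, at 10 °C, showed where to look: its starting material read 59.2 % at 80.0 min and 60.8 % at 240 min, so it had stopped, while its target fell to 2.1 %. The maple run stopped as well.

common to all: starting material 15 mM
- maple: coupling partner 12 mM; second substrate 15 mM; third substrate 7.5 mM; temperature 25 °C; the very flask that is asked about, followed so far
- birch: coupling partner 12 mM; second substrate 15 mM; third substrate 7.5 mM; temperature 10 °C; run made earlier
- flask: coupling partner 12.0 mM; second substrate 15.0 mM; third substrate 7.50 mM; temperature 25 °C; time 2.0 h

- maple (time / min: target / %, starting material / %): 15.0: 12.1, 67.8; 40.0: 7.7, 63.8; 80.0: 10.1, 64.4; 120: 8.0, 62.7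
- birch (time / min: target / %, starting material / %): 30.0: 22.6, 67.7; 80.0: 13.9, 59.2; 180: 4.7, 57.7; 240: 2.1, 60.8

(standard deviation of a reading: 1 percentage point)

- theta: at 2.0 h add coupling partner, 50.0 % of the amount charged, then wait 2.0 h
- alpha: at 2.0 h take out 90 % of the target then present, then wait 2.0 h
- eta: at 2.0 h raise the temperature by 25 K, then wait 2.0 h
- delta: change nothing and wait 2.0 h more

1. target, in percent of the starting material first charged, at 2.0 h
2. which option adds most target ("none" when 2 percentage points or less is all one gets) (theta / alpha / eta / delta / none)
3. target present, with what was taken out counted in, in percent of the starting material first charged, after eta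
4. target present, with what was taken out counted in, in percent of the starting material first charged, after delta

- removed target is counted in
- additions bring no volume worth counting

From 40.0 min on, the starting material in the maple run averaged 63.6 %, so it had not stopped for lack of itself. That pointed at the coupling partner, the concentration I took to set the rate at which starting material was used.

I then solved two extreme flasks. If the coupling partner went wholly to starting material, 20.0 % of the starting material remained. If the second and third substrates took it wholly, the starting material stayed at its charge. I took those substrates to compete for the same partner, so I placed the maple flask between these extremes.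

The readings placed it there: 5.46 mM had reacted, less than the 12 mM of partner charged. So the readings gave 45.5 % as the capture share, the part of the charged coupling partner taken by starting material.

Target in the maple run averaged 8.60 % over those readings, flat within the scatter of 1 percentage point, so 23.6 % of what had reacted stood as target. I committed to 8.60 % at 2.0 h, with no gain from waiting.

The forecast gave 8.8 % at 2.0 h, 8.7 % after delta, and eta as the best option with 24 %, reading a balance “with the target favoured by heat”.

The simulation gave 8.65 %, 8.65 % after delta, and eta as the best option with 24.5 %, a gain of 16 points.

    starting material + coupling partner → target (k = 5.34 L mol⁻¹ min⁻¹, Ea = 38.0 kJ mol⁻¹)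
    second substrate + coupling partner → second product (k = 2.35 L mol⁻¹ min⁻¹, Ea = 56.0 kJ mol⁻¹)
    third substrate + coupling partner → third product (k = 9.48 L mol⁻¹ min⁻¹, Ea = 50.0 kJ mol⁻¹)
    target ⇌ isomer of the product (K = 3.10, k = 0.121 min⁻¹, Ea = 85.0 kJ mol⁻¹, ΔH = −62.0 kJ mol⁻¹)
    (constants at 25 °C)

In this flask the coupling steps ran while partner was there: it stood at 17.5 % at 12.0 min and at 0 % at 120 min, the limiting reagent, with starting material at 64.5 %. By their own step, target and isomer of the product relaxed with a half-life of 4.33 min, far shorter than the 2.0 h, and at 120 min they stood at 8.65 % and 26.8 %. As an estimate, the capture share put on theta's added partner gives 4.3 points; theta added 4.5 points. With 3.0 mM of partner, the neighbour should keep 90.9 % of its starting material and reach 2.15 % target; it holds 91.3 % and 2.11 %.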